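The easy step is a fork: catalyst intermediate A, once made, goes either forward to catalyst intermediate B or into the trap.

    starting material + free catalyst → catalyst intermediate A (k1 = 3.4 L mol⁻¹ h⁻¹)
    catalyst intermediate A → catalyst intermediate B (k2 = 41 h⁻¹)
    catalyst intermediate B ⇌ free catalyst + product (K3 = 14 M, k3 = 150 h⁻¹)
    catalyst intermediate A + capture agent → trapped intermediate (k4 = 7.3 L mol⁻¹ h⁻¹)

starting material 2.2 M; capture agent 0.110 M; free catalyst 44 mM

1. the form that holds most of the catalyst when 30% of the starting material are converted (free catalyst / catalyst intermediate A / catalyst intermediate B / trapped intermediate)
2. its share of the catalyst then
3. apparent order in free catalyst when 30% of the starting material are converted (percent change of the rate of making product for one percent more free catalyst charged)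

I carry one quantity, the trap odds: the rate of capture over the rate of forward passage from catalyst intermediate A, with capture agent as charged, 0.0196. Catalyst intermediate A cancels from this ratio, so the odds need no concentration of any catalyst form. Forward passage is far faster than capture, so I treat trapping as a small correction to turnover and compute the correction directly.

At 30% conversion, the starting material consumed amounts to 15.0 catalyst charges. The first way multiplies the odds by these passes and puts 29.4% of the catalyst in the trap. The second way follows the capture agent, whose charge is 2.50 catalyst charges. Each capture spends one unit of it, and the odds shrink with what remains, so the capture agent decays exponentially with the passes. That leaves 88.9% of its charge, which means 27.7% of the catalyst is trapped.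

The two ways part by 1.7 percentage points, and the first one cheats: it holds the capture agent at its charge while the trap consumes it. I commit to the second figure. The remaining 72.3% stays in the round, where, by my estimate, free catalyst is taken up more slowly than either catalyst intermediate A or catalyst intermediate B moves forward. I therefore expect free catalyst as the resting state. My reckoning stops there, without an order.

The forecast names free catalyst at 60%, with an order of 1.37. Its ground for an order above one is that “the amount trapped at a given conversion is set by product made, almost independent of catalyst charged”.

The simulation gives free catalyst at 60.4%, an order of 1.4 and 27.1% trapped, which the first way overshoots by more than the second. At that conversion, the same run without capture has an order of 1.0 instead of 1.4, and a rate 1.39 times the actual one. At 40.0 h, with product at 87.4% of the starting material charged and counted as the passes, the same odds give 72.5% of the catalyst trapped; the flask then holds 72.5% as trapped intermediate.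

Its constants were chosen freely, and the outcome is calculated.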